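The route rests on forming the C5–O bond of ring A last. The key step exploits the peri relationship between the C4 carbonyl oxygen of ring C and C5–H of ring A. The ketone steers a ruthenium catalyst to that single C–H bond (the carbonyl's other neighbour, C3, carries methoxy), and a hypervalent iodine oxidant turns it into C5–O in one operation. The precursor is therefore the simpler 3,7,8-trimethoxy-2-(2-methoxyphenyl)chromen-4-one, assembled by Baker–Venkataraman chemistry from 1,2,3-trimethoxybenzene, methoxyacetyl chloride and 2-methoxybenzoyl chloride. A final O-methylation of the new 5-hydroxyl gives the target. All other oxygens are carried as the target's own methyl ethers, so no protecting group is needed.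

Key step: step 4

Remark on the chemistry: ester 9 is assumed to persist in CF3CO2H/(CF3CO)2O and is cleaved only after the oxidant has been reduced, because free phenol 10 has its C5 hydroxyl para to the C8 methoxy and the iodine reagent would oxidise it to a quinone; in step 1 the arene and acid chloride are premixed before AlCl3 is added, so that acylation can outrun loss of CO from the alkoxy-substituted acylium ion.

Step 1
Reactants: 1 1,2,3-trimethoxybenzene; 2 methoxyacetyl chloride
Product: 4 1-(2-hydroxy-3,4-dimethoxyphenyl)-2-methoxyethan-1-one, via 2,3,4-trimethoxyphenyl ketone 3 (not isolated)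
Conditions: AlCl3 (2.5 equiv, added in portions to premixed 1 and 2), CH2Cl2, 0 °C → 40 °C; then 1 M HCl (aq), 0 °C
Reagents that add atoms: none
Why: Friedel–Crafts acylation at C4 of 1 (para to the C1 methoxy, ortho to the C3 methoxy; C4 and C6 are equivalent) gives ketone 3, whose carbonyl and ortho methoxy chelate AlCl3 so that only this ether is cleaved, as chloromethane, to the hydrogen-bonded phenol.

Step 2
Reactants: 4 1-(2-hydroxy-3,4-dimethoxyphenyl)-2-methoxyethan-1-one; 5 2-methoxybenzoyl chloride
Product: 6 2,3-dimethoxy-6-(methoxyacetyl)phenyl 2-methoxybenzoate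
Conditions: pyridine, DMAP (cat.), 0 °C → rt
Reagents that add atoms: none
Why: O-acylation of a phenol by an acid chloride under nucleophilic catalysis, where the acylpyridinium formed with DMAP should overcome the flanked, hydrogen-bonded hydroxyl.

Step 3
Reactants: 6 2,3-dimethoxy-6-(methoxyacetyl)phenyl 2-methoxybenzoate
Product: 8 3,7,8-trimethoxy-2-(2-methoxyphenyl)-4H-chromen-4-one, via 1,3-diketone 7 (not isolated)
Conditions: KOtBu (2.2 equiv), THF, 0 °C → rt; 1 M HCl (aq) work-up, crude 7 taken on; AcOH, H2SO4 (cat.), 90 °C
Reagents that add atoms: none
Why: Baker–Venkataraman rearrangement (the enolate of the α-methoxy ketone attacks the neighbouring aryl ester, an intramolecular Claisen O-to-C acyl transfer) followed by acid-catalysed cyclodehydration of the resulting o-hydroxyaryl 1,3-diketone, which closes the pyranone ring C with the methoxy group at C3.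

Step 4
Reactants: 8 3,7,8-trimethoxy-2-(2-methoxyphenyl)-4H-chromen-4-one
Product: 10 5-hydroxy-3,7,8-trimethoxy-2-(2-methoxyphenyl)-4H-chromen-4-one, via C5 trifluoroacetate 9 (not isolated)
Conditions: [RuCl2(p-cymene)]2 (5 mol%), PhI(OCOCF3)2 (1.5 equiv, added in portions), CF3CO2H/(CF3CO)2O, 80 °C; then Na2S2O3 (aq), 0 °C; NaHCO3 (aq), THF, rt
Reagents that add atoms: [bis(trifluoroacetoxy)iodo]benzene, O=C(OI(OC(=O)C(F)(F)F)c1ccccc1)C(F)(F)F (delivers the C5 oxygen as trifluoroacetate; the same carboxylate is present as solvent trifluoroacetic acid, OC(=O)C(F)(F)F)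
Why: A divalent ruthenium trifluoroacetate formed from [RuCl2(p-cymene)]2 in CF3CO2H binds the C4 carbonyl oxygen of ring C and cleaves the peri C5–H bond of ring A by carboxylate-assisted concerted metalation–deprotonation, giving a five-membered ruthenacycle (Ru, O, C4, C4a, C5). PhI(OCOCF3)2 oxidises this to a tetravalent ruthenium aryl trifluoroacetate, C–O reductive elimination releases ester 9 and returns divalent ruthenium, and aqueous bicarbonate then cleaves the ester to phenol 10. The closest known reaction type is the ketone-directed ortho C–H oxygenation of aryl ketones, chromones and flavones with this catalyst and oxidant. No ring is closed and no stereocenter is formed. The step needs C5 selectivity over C6–H of ring A and the C–H bonds of ring B: only C5–H can reach the carbonyl-bound metal through a five-membered metallacycle, the other neighbour of the carbonyl (C3) carries methoxy, and hydrogen bonding or protonation of the pyranone carbonyl by CF3CO2H lowers the nucleophilicity of both aryl ether rings toward the iodine reagent, which is kept at low concentration by portionwise addition. The product stays masked as the electron-poor trifluoroacetate until thiosulfate has destroyed the oxidant, which protects the para-related C5 oxygen and C8 methoxy from quinone formation.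

Step 5
Reactants: 10 5-hydroxy-3,7,8-trimethoxy-2-(2-methoxyphenyl)-4H-chromen-4-one
Product: 11 3,5,7,8-tetramethoxy-2-(2-methoxyphenyl)-4H-chromen-4-one
Conditions: MeI (3 equiv), K2CO3, DMF, 50 °C
Reagents that add atoms: iodomethane, CI
Why: Williamson O-methylation of the only free hydroxyl, where the polar aprotic solvent, excess MeI and gentle heating should overcome the hydrogen bond between the C5 hydroxyl and the C4 carbonyl.

Compound list
1 | 1,2,3-trimethoxybenzene | COc1cccc(OC)c1OC | starting material
2 | methoxyacetyl chloride | COCC(=O)Cl | starting material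
3 | 2-methoxy-1-(2,3,4-trimethoxyphenyl)ethan-1-one | COCC(=O)c1ccc(OC)c(OC)c1OC | intermediate (formed in flask, not isolated)
4 | 1-(2-hydroxy-3,4-dimethoxyphenyl)-2-methoxyethan-1-one | COCC(=O)c1ccc(OC)c(OC)c1O | intermediate
5 | 2-methoxybenzoyl chloride | COc1ccccc1C(=O)Cl | starting material
6 | 2,3-dimethoxy-6-(methoxyacetyl)phenyl 2-methoxybenzoate | COCC(=O)c1ccc(OC)c(OC)c1OC(=O)c1ccccc1OC | intermediate
7 | 1-(2-hydroxy-3,4-dimethoxyphenyl)-2-methoxy-3-(2-methoxyphenyl)propane-1,3-dione (racemic at C2, enolisable) | COC(C(=O)c1ccccc1OC)C(=O)c1ccc(OC)c(OC)c1O | intermediate (formed in flask, not isolated)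
8 | 3,7,8-trimethoxy-2-(2-methoxyphenyl)-4H-chromen-4-one | COc1ccccc1-c1oc2c(OC)c(OC)ccc2c(=O)c1OC | intermediate (precursor of the key step)
9 | 3,7,8-trimethoxy-2-(2-methoxyphenyl)-4-oxo-4H-chromen-5-yl trifluoroacetate | COc1ccccc1-c1oc2c(OC)c(OC)cc(OC(=O)C(F)(F)F)c2c(=O)c1OC | intermediate (formed in flask, not isolated)
10 | 5-hydroxy-3,7,8-trimethoxy-2-(2-methoxyphenyl)-4H-chromen-4-one | COc1ccccc1-c1oc2c(OC)c(OC)cc(O)c2c(=O)c1OC | intermediate (product of the key step)
11 | 3,5,7,8-tetramethoxy-2-(2-methoxyphenyl)-4H-chromen-4-one (no stereocenters) | COc1ccccc1-c1oc2c(OC)c(OC)cc(OC)c2c(=O)c1OC | target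

Total step count: 5
Longest linear sequence: 5 steps (1 → 4 → 6 → 8 → 10 → 11)

Steps most likely to fail

Step 4. What may go wrong: direct electrophilic attack of the iodine reagent on ring A at C6 (ortho to the C7 methoxy, para to the ring oxygen) or on ring B could outrun the chelation-directed metalation. Ruthenium could also be held unproductively between the C3 methoxy and the C4 carbonyl, or the C5 oxygen could be unmasked early and oxidised on to the quinone. Fallback: the C5 oxygen would be bought instead of made, by running the same assembly on a tetraoxygenated arene; this sets out from 2 and 5 and comes back to the route at target 11, bypassing 8 to 10. Purchased 1,2,3,5-tetramethoxybenzene F1 would be acylated with 2 and AlCl3 as in step 1, passing through 2-methoxy-1-(2,3,4,6-tetramethoxyphenyl)ethan-1-one F2 in the flask to 1-(2-hydroxy-3,4,6-trimethoxyphenyl)-2-methoxyethan-1-one F3. O-Aroylation with 5 (pyridine, DMAP) should give 3,5,6-trimethoxy-2-(methoxyacetyl)phenyl 2-methoxybenzoate F4. Baker–Venkataraman transfer with KOtBu to 1-(2-hydroxy-3,4,6-trimethoxyphenyl)-2-methoxy-3-(2-methoxyphenyl)propane-1,3-dione F5, followed by AcOH/H2SO4 cyclodehydration, should give 11 directly. The price is a regiochemical question in the ether cleavage: of the two methoxy groups flanking the carbonyl of F2, the buttressed one next to the C3 methoxy is expected to be lost, and this would have to be confirmed because the other outcome leads to the 5,6,7-isomer.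

Step 1. What may go wrong: the alkoxy-substituted acylium ion could lose carbon monoxide, which turns the acylating agent into a methoxymethylating or chloromethylating one, and excess AlCl3 could cleave a second ether (the central ring methoxy or the side-chain methoxy). Fallback: the arene would be made the nucleophile, so that no acylium ion is involved; this sets out from 1 and comes back at 4, with 3 isolated on the way. Directed ortho-lithiation of 1 (n-BuLi, TMEDA, THF, 0 °C) should give (2,3,4-trimethoxyphenyl)lithium F6. Addition to purchased 2-methoxy-N-methoxy-N-methylacetamide (COCC(=O)N(C)OC; THF, −78 °C → 0 °C, then aqueous HCl) would give ketone 3 without over-addition. BCl3 (1.1 equiv, CH2Cl2, −78 °C → 0 °C) would then cleave only the methoxy ortho to the carbonyl, through the six-membered boron chelate, to give 4.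

Step 3. What may go wrong: the base could cleave the aryl ester back to phenol 4 in competition with acyl transfer, or the doubly activated α-methoxy diketone could fragment by retro-Claisen reaction in hot acid before the ring closes. Fallback: an Allan–Robinson condensation, which needs neither strong base nor strong acid; it sets out from 4 and comes back at 8, bypassing 6 and 7. 2-Methoxybenzoic anhydride F7 would be prepared from 5 and 2-methoxybenzoic acid in pyridine. Heating 4 with F7 and potassium 2-methoxybenzoate at about 170 °C, followed by brief aqueous KOH/EtOH treatment to destroy excess anhydride, should give 8 in one thermal operation.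

Further compounds
F1 | step 4 | 1,2,3,5-tetramethoxybenzene (purchased) | COc1cc(OC)c(OC)c(OC)c1
F2 | step 4 | 2-methoxy-1-(2,3,4,6-tetramethoxyphenyl)ethan-1-one | COCC(=O)c1c(OC)cc(OC)c(OC)c1OC
F3 | step 4 | 1-(2-hydroxy-3,4,6-trimethoxyphenyl)-2-methoxyethan-1-one | COCC(=O)c1c(OC)cc(OC)c(OC)c1O
F4 | step 4 | 3,5,6-trimethoxy-2-(methoxyacetyl)phenyl 2-methoxybenzoate | COCC(=O)c1c(OC)cc(OC)c(OC)c1OC(=O)c1ccccc1OC
F5 | step 4 | 1-(2-hydroxy-3,4,6-trimethoxyphenyl)-2-methoxy-3-(2-methoxyphenyl)propane-1,3-dione (racemic at C2, enolisable) | COC(C(=O)c1ccccc1OC)C(=O)c1c(OC)cc(OC)c(OC)c1O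
F6 | step 1 | (2,3,4-trimethoxyphenyl)lithium | [Li]c1ccc(OC)c(OC)c1OC
F7 | step 3 | 2-methoxybenzoic anhydride | COc1ccccc1C(=O)OC(=O)c1ccccc1OC
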